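**Retrosynthetic overview**

- The target is the C2-symmetric 4,4′-linked dimer of (S)-curcuphenol. The last operations are O-demethylation of the bis(methyl ether) and replacement of boron by hydrogen at both benzylic carbons.
- The strategy rests on the two benzylic methines C7/C7′. Each sits on ring carbon C5/C5′, next to the oxygen-bearing C4/C4′ of its benzene ring, and carries H, a methyl group and the C8 methylene of a homoprenyl chain. This is the pattern produced when a secondary 1-arylethyl carbamate is homologated by a primary alkyl boronic ester.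
- Key disconnection: both C7–C8 bonds, made in one operation by twofold lithiation–borylation of the (S,S)-bis(carbamate) of the biaryl with homoprenyl pinacol boronate.
- The bis(carbamate) comes from the (S,S)-diol, made by double asymmetric transfer hydrogenation of the 5,5′-diacetyl biaryl. That diketone comes from nickel-catalysed homocoupling of 5-bromo-2-methoxy-4-methylacetophenone, itself made from 2-hydroxy-4-methylacetophenone.
- No ring is formed. Both benzene rings are purchased and the biaryl bond is made in step 3.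

Key step: step 7

Assumption: the biaryl axis carries only two ortho methyl groups and should rotate freely at room temperature, so the two benzylic centres are the only stereogenic elements to control.

**Route**

Step 1
Reactants: 1 1-(2-hydroxy-4-methylphenyl)ethanone
Product: 2 1-(5-bromo-2-hydroxy-4-methylphenyl)ethanone
Conditions: NBS (1.05 equiv), MeCN, 0 °C → rt
Reagents that add atoms: N-bromosuccinimide, O=C1CCC(=O)N1Br
Why: Electrophilic aromatic bromination should go to C5, which is para to OH, meta to the acetyl group and the only unhindered activated position, so ring substitution should outrun α-bromination of the ketone.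

Step 2
Reactants: 2 1-(5-bromo-2-hydroxy-4-methylphenyl)ethanone
Product: 3 1-(5-bromo-2-methoxy-4-methylphenyl)ethanone
Conditions: MeI, K2CO3, DMF, 50 °C
Reagents that add atoms: iodomethane, CI
Why: Williamson O-methylation of the phenoxide gives an ether that is inert to s-BuLi and fluoride and can be cleaved at the end by thiolate.

Step 3
Reactants: 3 1-(5-bromo-2-methoxy-4-methylphenyl)ethanone (2 equiv)
Product: 4 5,5′-diacetyl-4,4′-dimethoxy-2,2′-dimethylbiphenyl
Conditions: NiBr2(PPh3)2 (10 mol%), Zn dust, Et4NI, THF, 50 °C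
Reagents that add atoms: none
Why: Nickel(0)-catalysed reductive homocoupling of aryl bromides (Ullmann-type, Zn as terminal reductant) tolerates aryl ketones and a single ortho substituent, so the C1–C1′ bond should form directly.

Step 4
Reactants: 4 5,5′-diacetyl-4,4′-dimethoxy-2,2′-dimethylbiphenyl
Product: 5 5,5′-bis[(1S)-1-hydroxyethyl]-4,4′-dimethoxy-2,2′-dimethylbiphenyl
Conditions: RuCl[(S,S)-TsDPEN](p-cymene) (2 mol% per C=O), HCO2H/Et3N (5:2), EtOAc, 40 °C; recrystallise
Reagents that add atoms: none
Why: Noyori–Ikariya asymmetric transfer hydrogenation with the (S,S)-catalyst should deliver hydride to the Re face of each aryl methyl ketone to give the (S)-carbinols under catalyst control; because the two reductions are independent, most wrong-sense reduction should end up in the meso diol, which is removed by crystallisation.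

Step 5
Reactants: 5 5,5′-bis[(1S)-1-hydroxyethyl]-4,4′-dimethoxy-2,2′-dimethylbiphenyl; 6 N,N-diisopropylcarbamoyl chloride
Product: 7 5,5′-bis[(1S)-1-(N,N-diisopropylcarbamoyloxy)ethyl]-4,4′-dimethoxy-2,2′-dimethylbiphenyl
Conditions: NaH (2.4 equiv), 6 (2.4 equiv), THF, 0 °C → 60 °C
Reagents that add atoms: none
Why: O-carbamoylation of the alkoxides is an acyl substitution at the carbamoyl carbon, so the C–O bonds at both stereocentres are untouched and the (S,S) configuration is retained.

Step 6
Reactants: 8 5-bromo-2-methylpent-2-ene; 9 2-isopropoxy-4,4,5,5-tetramethyl-1,3,2-dioxaborolane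
Product: 11 4,4,5,5-tetramethyl-2-(4-methylpent-3-en-1-yl)-1,3,2-dioxaborolane, via (4-methylpent-3-en-1-yl)magnesium bromide 10 (not isolated)
Conditions: Mg, THF, rt; then 9, −78 °C → rt; aqueous work-up
Reagents that add atoms: none
Why: Grignard formation followed by borylation with the isopropoxy pinacol borate at low temperature should give the primary alkyl boronic ester by displacement of isopropoxide without over-addition, the remote trisubstituted alkene being inert.

Step 7
Reactants: 7 5,5′-bis[(1S)-1-(N,N-diisopropylcarbamoyloxy)ethyl]-4,4′-dimethoxy-2,2′-dimethylbiphenyl; 11 4,4,5,5-tetramethyl-2-(4-methylpent-3-en-1-yl)-1,3,2-dioxaborolane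
Product: 14 4,4′-dimethoxy-2,2′-dimethyl-5,5′-bis[(2S)-6-methyl-2-(4,4,5,5-tetramethyl-1,3,2-dioxaborolan-2-yl)hept-5-en-2-yl]biphenyl, via dilithiated bis-carbamate 12 (not isolated), via bis-boronate ate complex 13 (not isolated)
Conditions: s-BuLi (2.6 equiv), Et2O, −78 °C, 1 h; 11 (3 equiv), −78 °C, 2 h; MgBr2·OEt2/MeOH, −78 °C → rt, 16 h; aq. NH4Cl
Reagents that add atoms: none
Why: s-BuLi should remove each carbamate-activated benzylic proton with retention to give the chelated, configurationally stable dilithio species 12, which is borylated on the face the lithium occupied to give ate complex 13; on warming with MgBr2/MeOH the homoprenyl group shifts from boron to carbon anti to the departing carbamate (1,2-metallate rearrangement), forming both C7–C8 bonds. The closest known reaction type is the lithiation–borylation of enantioenriched secondary benzylic carbamates with primary alkyl pinacol boronates to give tertiary boronic esters. No ring is closed. Each new boron-bearing stereocentre is set by substrate control alone: the (S)-carbamate configuration is transferred stereospecifically (retention in lithiation and borylation, inversion at carbon in the migration), so (S,S)-7 should give (S,S)-14. The step needs deprotonation at the benzylic C–H and not at the ring or the aryl methyl groups, which the complex-induced proximity effect of the carbamate carbonyl should secure. It also needs irreversible collapse of the ate complex at a crowded ortho-methoxy centre, which the unhindered primary migrating group and the MgBr2/MeOH additive are meant to secure; the two sites are remote and should react independently.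

Step 8
Reactants: 14 4,4′-dimethoxy-2,2′-dimethyl-5,5′-bis[(2S)-6-methyl-2-(4,4,5,5-tetramethyl-1,3,2-dioxaborolan-2-yl)hept-5-en-2-yl]biphenyl
Product: 15 4,4′-dimethoxy-2,2′-dimethyl-5,5′-bis[(2S)-6-methylhept-5-en-2-yl]biphenyl
Conditions: TBAF·3H2O (3 equiv per boron), toluene, 45 °C
Reagents that add atoms: none
Why: Fluoride-promoted protodeboronation of tertiary benzylic boronic esters proceeds by front-side protonation of the fluoride-activated boronate by water, so each C–B bond should become C–H with retention, leaving both centres (S); ethers and alkenes are inert.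

Step 9
Reactants: 15 4,4′-dimethoxy-2,2′-dimethyl-5,5′-bis[(2S)-6-methylhept-5-en-2-yl]biphenyl
Product: 16 2,2′-dimethyl-5,5′-bis[(2S)-6-methylhept-5-en-2-yl]biphenyl-4,4′-diol (CNP0163343.1)
Conditions: NaSEt (8 equiv), DMF, 130 °C; then aq. HCl
Reagents that add atoms: none
Why: Thiolate SN2 attack at the O-methyl carbons cleaves both aryl methyl ethers under non-acidic conditions that should neither cyclise the trisubstituted alkenes nor epimerise the non-acidic benzylic centres.

**Compound list**

1 | 1-(2-hydroxy-4-methylphenyl)ethanone | CC(=O)c1ccc(C)cc1O | starting material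
2 | 1-(5-bromo-2-hydroxy-4-methylphenyl)ethanone | CC(=O)c1cc(Br)c(C)cc1O | intermediate
3 | 1-(5-bromo-2-methoxy-4-methylphenyl)ethanone | COc1cc(C)c(Br)cc1C(C)=O | intermediate
4 | 5,5′-diacetyl-4,4′-dimethoxy-2,2′-dimethylbiphenyl | COc1cc(C)c(-c2cc(C(C)=O)c(OC)cc2C)cc1C(C)=O | intermediate
5 | 5,5′-bis[(1S)-1-hydroxyethyl]-4,4′-dimethoxy-2,2′-dimethylbiphenyl | COc1cc(C)c(-c2cc([C@H](C)O)c(OC)cc2C)cc1[C@H](C)O | intermediate
6 | N,N-diisopropylcarbamoyl chloride | CC(C)N(C(C)C)C(Cl)=O | starting material
7 | 5,5′-bis[(1S)-1-(N,N-diisopropylcarbamoyloxy)ethyl]-4,4′-dimethoxy-2,2′-dimethylbiphenyl | Cc1cc(OC)c([C@H](C)OC(=O)N(C(C)C)C(C)C)cc1-c1cc([C@H](C)OC(=O)N(C(C)C)C(C)C)c(OC)cc1C | intermediate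
8 | 5-bromo-2-methylpent-2-ene | CC(C)=CCCBr | starting material
9 | 2-isopropoxy-4,4,5,5-tetramethyl-1,3,2-dioxaborolane | CC(C)OB1OC(C)(C)C(C)(C)O1 | starting material
10 | (4-methylpent-3-en-1-yl)magnesium bromide | CC(C)=CCC[Mg]Br | intermediate (not isolated)
11 | 4,4,5,5-tetramethyl-2-(4-methylpent-3-en-1-yl)-1,3,2-dioxaborolane | CC(C)=CCCB1OC(C)(C)C(C)(C)O1 | intermediate
12 | dilithiated bis-carbamate (each benzylic H of 7 replaced by Li with retention) | Cc1cc(OC)c([C@]([Li])(C)OC(=O)N(C(C)C)C(C)C)cc1-c1cc([C@]([Li])(C)OC(=O)N(C(C)C)C(C)C)c(OC)cc1C | intermediate (not isolated)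
13 | bis-boronate ate complex, dilithium salt (each benzylic carbon bound to a tetracoordinate pinacolato(homoprenyl)borate) | Cc1cc(OC)c([C@]([B-]2(CCC=C(C)C)OC(C)(C)C(C)(C)O2)(C)OC(=O)N(C(C)C)C(C)C)cc1-c1cc([C@]([B-]2(CCC=C(C)C)OC(C)(C)C(C)(C)O2)(C)OC(=O)N(C(C)C)C(C)C)c(OC)cc1C.[Li+].[Li+] | intermediate (not isolated)
14 | 4,4′-dimethoxy-2,2′-dimethyl-5,5′-bis[(2S)-6-methyl-2-(4,4,5,5-tetramethyl-1,3,2-dioxaborolan-2-yl)hept-5-en-2-yl]biphenyl | Cc1cc(OC)c([C@@](B2OC(C)(C)C(C)(C)O2)(C)CCC=C(C)C)cc1-c1cc([C@@](B2OC(C)(C)C(C)(C)O2)(C)CCC=C(C)C)c(OC)cc1C | intermediate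
15 | 4,4′-dimethoxy-2,2′-dimethyl-5,5′-bis[(2S)-6-methylhept-5-en-2-yl]biphenyl | Cc1cc(OC)c([C@@H](C)CCC=C(C)C)cc1-c1cc([C@@H](C)CCC=C(C)C)c(OC)cc1C | intermediate
16 | 2,2′-dimethyl-5,5′-bis[(2S)-6-methylhept-5-en-2-yl]biphenyl-4,4′-diol (CNP0163343.1) | CC(C)=CCC[C@H](C)c1cc(-c2cc([C@@H](C)CCC=C(C)C)c(O)cc2C)c(C)cc1O | target

**Step count**

Total steps: 9. Longest linear sequence: 8 steps (1 → 2 → 3 → 4 → 5 → 7 → 14 → 15 → 16, i.e. steps 1–5 and 7–9); step 6 is a one-step branch.

**Steps most likely to fail**

Step 7. The second benzylic deprotonation may stall or the dilithio species may aggregate and precipitate. Ate-complex formation at the crowded, electron-rich carbanions may also be slow and reversible, which would return carbamate, give mono-homologated material or erode configuration. The fallback sets out from diketone 4, avoids boron at the benzylic carbon and returns at 15. Horner–Wadsworth–Emmons olefination of 4 (triethyl phosphonoacetate, NaH, THF, reflux) would give diethyl (2E,2′E)-3,3′-(4,4′-dimethoxy-6,6′-dimethylbiphenyl-3,3′-diyl)bis(but-2-enoate) F1, purified to the E,E isomer because alkene geometry dictates the sense of the next step. Copper hydride conjugate reduction (Cu(OAc)2, p-Tol-BINAP, PMHS, t-BuOH, toluene; ligand antipode chosen on the monomeric enoate to give the 3S ester) would then give diethyl (3S,3′S)-3,3′-(4,4′-dimethoxy-6,6′-dimethylbiphenyl-3,3′-diyl)dibutanoate F2. LiAlH4 reduction would give (3S,3′S)-3,3′-(4,4′-dimethoxy-6,6′-dimethylbiphenyl-3,3′-diyl)bis(butan-1-ol) F3, and I2/PPh3/imidazole would give 5,5′-bis[(2S)-4-iodobutan-2-yl]-4,4′-dimethoxy-2,2′-dimethylbiphenyl F4. Copper-catalysed coupling of F4 with (2-methylprop-1-en-1-yl)magnesium bromide (CuI, THF, −20 → 0 °C) would attach the isobutenyl ends and deliver 15, from which step 9 follows.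

Step 8. Protonolysis of two crowded tertiary C–B bonds on an electron-rich arene may be slow or stop after one site, and retention may be eroded or boron lost oxidatively to the tertiary alcohol. The fallback sets out from diketone 4 and returns at 15, installing the benzylic hydrogens by hydrogenation. Double enolate alkylation of 4 (LDA, THF, −78 °C; 1-bromo-3-methylbut-2-ene) would give 1,1′-(4,4′-dimethoxy-6,6′-dimethylbiphenyl-3,3′-diyl)bis(5-methylhex-4-en-1-one) F5. Wittig methylenation (Ph3PCH3Br, KOt-Bu, THF, reflux) would give 4,4′-dimethoxy-2,2′-dimethyl-5,5′-bis(6-methylhepta-1,5-dien-2-yl)biphenyl F6. Iridium-catalysed asymmetric hydrogenation of the two terminal aryl-substituted alkenes ([Ir(cod)(phosphinite–oxazoline)]BArF, H2 1 bar, CH2Cl2, rt; ligand antipode chosen for the S centres) should then give 15. The trialkyl-substituted chain alkenes are poor substrates for such catalysts at low pressure and should remain.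

Step 4. Reduction of two ortho-methoxy ketones may be sluggish and not fully face-selective, leaving mono-reduced material and a meso diol that is hard to remove. The fallback sets out from bromo ketone 3 and returns at bis(carbamate) 7, fixing the stereocentre on the monomer where it can be enriched before the biaryl bond is made. Oxazaborolidine-catalysed borane reduction of 3 ((R)-Me-CBS, BH3·SMe2, THF) would give (1S)-1-(5-bromo-2-methoxy-4-methylphenyl)ethanol F7, upgraded by crystallisation. Carbamoylation with 6 (NaH, THF) would give (1S)-1-(5-bromo-2-methoxy-4-methylphenyl)ethyl N,N-diisopropylcarbamate F8. One-pot Miyaura borylation of half of F8 (Pd(dppf)Cl2, B2pin2 0.5 equiv, KOAc, dioxane, 90 °C) would form (1S)-1-[2-methoxy-4-methyl-5-(4,4,5,5-tetramethyl-1,3,2-dioxaborolan-2-yl)phenyl]ethyl N,N-diisopropylcarbamate F9 in situ. Adding aqueous K3PO4 would then drive Suzuki coupling of F9 with the remaining F8 to give 7.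

**Further compounds**

F1 | step 7 | diethyl (2E,2′E)-3,3′-(4,4′-dimethoxy-6,6′-dimethylbiphenyl-3,3′-diyl)bis(but-2-enoate) | CCOC(=O)/C=C(\C)c1cc(-c2cc(/C(C)=C/C(=O)OCC)c(OC)cc2C)c(C)cc1OC
F2 | step 7 | diethyl (3S,3′S)-3,3′-(4,4′-dimethoxy-6,6′-dimethylbiphenyl-3,3′-diyl)dibutanoate | CCOC(=O)C[C@H](C)c1cc(-c2cc([C@@H](C)CC(=O)OCC)c(OC)cc2C)c(C)cc1OC
F3 | step 7 | (3S,3′S)-3,3′-(4,4′-dimethoxy-6,6′-dimethylbiphenyl-3,3′-diyl)bis(butan-1-ol) | OCC[C@H](C)c1cc(-c2cc([C@@H](C)CCO)c(OC)cc2C)c(C)cc1OC
F4 | step 7 | 5,5′-bis[(2S)-4-iodobutan-2-yl]-4,4′-dimethoxy-2,2′-dimethylbiphenyl | ICC[C@H](C)c1cc(-c2cc([C@@H](C)CCI)c(OC)cc2C)c(C)cc1OC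
F5 | step 8 | 1,1′-(4,4′-dimethoxy-6,6′-dimethylbiphenyl-3,3′-diyl)bis(5-methylhex-4-en-1-one) | COc1cc(C)c(-c2cc(C(=O)CCC=C(C)C)c(OC)cc2C)cc1C(=O)CCC=C(C)C
F6 | step 8 | 4,4′-dimethoxy-2,2′-dimethyl-5,5′-bis(6-methylhepta-1,5-dien-2-yl)biphenyl | COc1cc(C)c(-c2cc(C(=C)CCC=C(C)C)c(OC)cc2C)cc1C(=C)CCC=C(C)C
F7 | step 4 | (1S)-1-(5-bromo-2-methoxy-4-methylphenyl)ethanol | COc1cc(C)c(Br)cc1[C@H](C)O
F8 | step 4 | (1S)-1-(5-bromo-2-methoxy-4-methylphenyl)ethyl N,N-diisopropylcarbamate | COc1cc(C)c(Br)cc1[C@H](C)OC(=O)N(C(C)C)C(C)C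
F9 | step 4 | (1S)-1-[2-methoxy-4-methyl-5-(4,4,5,5-tetramethyl-1,3,2-dioxaborolan-2-yl)phenyl]ethyl N,N-diisopropylcarbamate | COc1cc(C)c(B2OC(C)(C)C(C)(C)O2)cc1[C@H](C)OC(=O)N(C(C)C)C(C)C
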